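The route rests on disconnecting the C2=C3 double bond of the furan ring. Both carbons are latent carbonyl carbons: C2 (attached to O1 and ring B) is the ester carbon of an O-aroyl group on the ring A phenol oxygen O1, and C3 (attached to C3a and its one-carbon substituent) is the ketone carbon of an ortho acetyl group. Low-valent titanium should couple the two carbonyls reductively and, in one operation, close the furan and deliver the complete 2-aryl-3-methylbenzofuran skeleton. The precursor is therefore an acetophenone of ring A carrying a benzyl ether on one flanking oxygen and a bis-MOM-protected 2,4-dihydroxybenzoate ester on the other.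

Key step: step 5

Remark: benzofuran numbering (O1, C2, C3, C3a, C4–C7, C7a) is used, ring A being the benzo ring and ring B the 2-aryl group; the target is achiral, and the stereocentres of the transient intermediates 7 and 14 and of the fallback compounds F1, F2, F4 and F9 are racemic and disappear again.

Step 1
Reactants: 1 1-(2,6-dihydroxy-4-methoxyphenyl)ethanone
Product: 2 1-[2-(benzyloxy)-6-hydroxy-4-methoxyphenyl]ethanone
Conditions: BnBr (1 equiv), K2CO3, acetone, reflux
Reagents that add atoms: benzyl bromide, BrCc1ccccc1
Why: Williamson etherification; the two hydroxyls of 1 are equivalent by symmetry, so the first benzylation is unambiguous, and with one equivalent of BnBr the second is held back because the remaining hydroxyl is tied up in a chelated hydrogen bond to the acetyl oxygen.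

Step 2
Reactants: 3 methyl 2,4-dihydroxybenzoate
Product: 4 methyl 2,4-bis(methoxymethoxy)benzoate
Conditions: NaH, MOMCl, DMF, 0 °C to rt
Reagents that add atoms: chloromethyl methyl ether, COCCl
Why: Williamson-type O-alkylation with an α-chloro ether; NaH deprotonates both phenols, including the hydrogen-bonded 2-OH, and the phenoxides displace chloride from MOMCl to give the two mixed acetals, the methyl ester being inert.

Step 3
Reactants: 4 methyl 2,4-bis(methoxymethoxy)benzoate
Product: 5 2,4-bis(methoxymethoxy)benzoic acid
Conditions: LiOH·H2O, THF/MeOH/H2O, 50 °C; then cold 1 M HCl to pH 4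
Reagents that add atoms: lithium hydroxide, [Li+].[OH-]
Why: Saponification (acyl-oxygen ester hydrolysis); MOM acetals are stable to base and should survive a brief cold acidification to pH 4, which liberates the free acid.

Step 4
Reactants: 2 1-[2-(benzyloxy)-6-hydroxy-4-methoxyphenyl]ethanone; 5 2,4-bis(methoxymethoxy)benzoic acid
Product: 6 2-acetyl-3-(benzyloxy)-5-methoxyphenyl 2,4-bis(methoxymethoxy)benzoate
Conditions: DCC, DMAP (cat.), CH2Cl2, 0 °C to rt
Reagents that add atoms: none
Why: Steglich esterification; DCC activates acid 5 and DMAP relays the acyl group to the chelated, flanked phenol of 2 under conditions too mild to enolize the acetyl group, so no Baker–Venkataraman acyl shift is expected.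

Step 5
Reactants: 6 2-acetyl-3-(benzyloxy)-5-methoxyphenyl 2,4-bis(methoxymethoxy)benzoate
Product: 8 4-(benzyloxy)-2-[2,4-bis(methoxymethoxy)phenyl]-6-methoxy-3-methylbenzofuran, via cyclic titanium 2,3-diolate 7 (not isolated)
Conditions: TiCl3, Zn dust, pyridine, THF, reflux; slow addition of 6 at high dilution; aq. K2CO3 work-up
Reagents that add atoms: none
Why: Low-valent titanium generated from TiCl3 and Zn should transfer an electron to the aryl ketone, the more easily reduced of the two carbonyl groups, and the titanium-bound ketyl carbon then adds to the ester carbonyl held three atoms away to give the cyclic titanium diolate 7. The oxophilic metal then strips both oxygens from 7, a deoxygenation driven by strong Ti–O bonds and by the aromaticity of the new furan, which leaves the C2=C3 double bond. The closest known reaction type is the McMurry-type intramolecular reductive coupling of ortho-acyl aryl esters (oxo-esters) to benzofurans, which has a counterpart in the oxo-amide coupling to indoles. The furan ring is closed in a 5-exo-trig mode, the ketyl carbon attacking the exocyclic C=O of the ester across the O1–C7a–C3a tether. No stereocentre survives, since the two sp3 carbons of 7 become the sp2 carbons C2 and C3. The step needs reduction of the ketone before the ester and ring closure ahead of intermolecular pinacol dimerization, which the lower reduction potential of the aryl ketone, the rigid ortho-phenylene tether and slow addition at high dilution should secure; aryl ethers and acetals are tolerated by this reagent, and pyridine plus a basic work-up guard the MOM groups against traces of HCl.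

Step 6
Reactants: 8 4-(benzyloxy)-2-[2,4-bis(methoxymethoxy)phenyl]-6-methoxy-3-methylbenzofuran
Product: 9 4-(benzyloxy)-2-[2,4-bis(methoxymethoxy)phenyl]-6-methoxybenzofuran-3-carbaldehyde
Conditions: SeO2, 1,4-dioxane, reflux
Reagents that add atoms: selenium dioxide, O=[Se]=O
Why: Riley oxidation; the C3 methyl group is allylic to the electron-rich C2=C3 enol-ether bond of the furan, so SeO2 should attack it by the ene/[2,3]-sigmatropic sequence and carry it to the aldehyde, a vinylogous formate that resists further oxidation, while the benzyl and MOM ethers offer no comparably activated C–H bond.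

Step 7
Reactants: 9 4-(benzyloxy)-2-[2,4-bis(methoxymethoxy)phenyl]-6-methoxybenzofuran-3-carbaldehyde
Product: 10 2-[2,4-bis(methoxymethoxy)phenyl]-4-hydroxy-6-methoxybenzofuran-3-carbaldehyde
Conditions: H2 (1 atm), Pd/C, EtOAc, rt
Reagents that add atoms: none
Why: Catalytic hydrogenolysis of an aryl benzyl ether; O–CH2Ph cleavage on Pd/C at 1 atm is much faster than reduction of the aldehyde, which is deactivated as a vinylogous formate, and the acetals are inert, the reaction being stopped after uptake of one equivalent of H2.

Step 8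
Reactants: 10 2-[2,4-bis(methoxymethoxy)phenyl]-4-hydroxy-6-methoxybenzofuran-3-carbaldehyde; 11 3-chloro-3-methylbut-1-yne
Product: 12 2-[2,4-bis(methoxymethoxy)phenyl]-6-methoxy-4-[(2-methylbut-3-yn-2-yl)oxy]benzofuran-3-carbaldehyde
Conditions: DBU, CuCl2·2H2O (cat.), MeCN, 0 °C to rt
Reagents that add atoms: none
Why: Copper-catalysed propargylic etherification of a phenol with a tertiary propargylic chloride (the standard entry to aryl 1,1-dimethylpropargyl ethers); DBU forms the phenoxide of the only free hydroxyl, O4, and the copper acetylide of 11 ionizes to an allenylidene-type electrophile that is captured at the tertiary carbon, a process that tolerates aldehydes and works well with carbonyl-bearing phenols.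

Step 9
Reactants: 12 2-[2,4-bis(methoxymethoxy)phenyl]-6-methoxy-4-[(2-methylbut-3-yn-2-yl)oxy]benzofuran-3-carbaldehyde
Product: 13 2-[2,4-bis(methoxymethoxy)phenyl]-6-methoxy-4-[(2-methylbut-3-en-2-yl)oxy]benzofuran-3-carbaldehyde
Conditions: H2 (1 atm), Pd/CaCO3 poisoned with Pb(OAc)2 (Lindlar catalyst), quinoline, EtOAc, rt
Reagents that add atoms: none
Why: Lindlar semihydrogenation; the poisoned palladium surface reduces the terminal alkyne to the vinyl group and stops there, leaving aldehyde, acetals and the aryl ether untouched, and it is done before any heating so that the propargyl ether cannot cyclize to a chromene.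

Step 10
Reactants: 13 2-[2,4-bis(methoxymethoxy)phenyl]-6-methoxy-4-[(2-methylbut-3-en-2-yl)oxy]benzofuran-3-carbaldehyde
Product: 15 2-[2,4-bis(methoxymethoxy)phenyl]-4-hydroxy-6-methoxy-5-(3-methylbut-2-en-1-yl)benzofuran-3-carbaldehyde, via 5H-benzofuran-4-one dienone 14 (not isolated)
Conditions: N,N-diethylaniline, 130 °C
Reagents that add atoms: none
Why: Aromatic Claisen rearrangement ([3,3]-sigmatropic shift with allyl inversion); the 1,1-dimethylallyl group can migrate only to C5, the one ortho position of O4 that carries hydrogen (the other ortho carbon is the ring-fusion atom C3a), giving dienone 14 whose single stereocentre is erased when it enolizes to the 5-prenyl phenol, and the weakly basic solvent suppresses acid-induced ether cleavage or chroman formation.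

Step 11
Reactants: 15 2-[2,4-bis(methoxymethoxy)phenyl]-4-hydroxy-6-methoxy-5-(3-methylbut-2-en-1-yl)benzofuran-3-carbaldehyde
Product: 16 2-(2,4-dihydroxyphenyl)-4-hydroxy-6-methoxy-5-(3-methylbut-2-en-1-yl)benzofuran-3-carbaldehyde
Conditions: 3 M aq. HCl, THF, 45 °C
Reagents that add atoms: none
Why: Acid-catalysed acetal hydrolysis; aryl MOM ethers cleave through the methoxymethyl oxocarbenium ion under dilute acid at a temperature at which the trisubstituted alkene is protonated only slowly, and the alcohol-free medium prevents the aldehyde and the new 2'-hydroxyl from being locked as a cyclic mixed acetal.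

Compound list
1 | 1-(2,6-dihydroxy-4-methoxyphenyl)ethanone (2',6'-dihydroxy-4'-methoxyacetophenone) | CC(=O)c1c(O)cc(OC)cc1O | starting material
2 | 1-[2-(benzyloxy)-6-hydroxy-4-methoxyphenyl]ethanone | CC(=O)c1c(OCc2ccccc2)cc(OC)cc1O | intermediate
3 | methyl 2,4-dihydroxybenzoate | COC(=O)c1ccc(O)cc1O | starting material
4 | methyl 2,4-bis(methoxymethoxy)benzoate | COC(=O)c1ccc(OCOC)cc1OCOC | intermediate
5 | 2,4-bis(methoxymethoxy)benzoic acid | OC(=O)c1ccc(OCOC)cc1OCOC | intermediate
6 | 2-acetyl-3-(benzyloxy)-5-methoxyphenyl 2,4-bis(methoxymethoxy)benzoate | CC(=O)c1c(OCc2ccccc2)cc(OC)cc1OC(=O)c1ccc(OCOC)cc1OCOC | intermediate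
7 | cyclic titanium 2,3-diolate of 4-(benzyloxy)-2-[2,4-bis(methoxymethoxy)phenyl]-6-methoxy-3-methyl-2,3-dihydrobenzofuran-2,3-diol, drawn as its TiCl2 diolate (cis, racemic, not isolated) | C[C@]12O[Ti](Cl)(Cl)O[C@@]1(c3ccc(OCOC)cc3OCOC)Oc3cc(OC)cc(OCc4ccccc4)c23 | intermediate
8 | 4-(benzyloxy)-2-[2,4-bis(methoxymethoxy)phenyl]-6-methoxy-3-methylbenzofuran | Cc1c(-c2ccc(OCOC)cc2OCOC)oc2cc(OC)cc(OCc3ccccc3)c12 | intermediate
9 | 4-(benzyloxy)-2-[2,4-bis(methoxymethoxy)phenyl]-6-methoxybenzofuran-3-carbaldehyde | O=Cc1c(-c2ccc(OCOC)cc2OCOC)oc2cc(OC)cc(OCc3ccccc3)c12 | intermediate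
10 | 2-[2,4-bis(methoxymethoxy)phenyl]-4-hydroxy-6-methoxybenzofuran-3-carbaldehyde | O=Cc1c(-c2ccc(OCOC)cc2OCOC)oc2cc(OC)cc(O)c12 | intermediate
11 | 3-chloro-3-methylbut-1-yne | CC(C)(Cl)C#C | starting material
12 | 2-[2,4-bis(methoxymethoxy)phenyl]-6-methoxy-4-[(2-methylbut-3-yn-2-yl)oxy]benzofuran-3-carbaldehyde | O=Cc1c(-c2ccc(OCOC)cc2OCOC)oc2cc(OC)cc(OC(C)(C)C#C)c12 | intermediate
13 | 2-[2,4-bis(methoxymethoxy)phenyl]-6-methoxy-4-[(2-methylbut-3-en-2-yl)oxy]benzofuran-3-carbaldehyde | O=Cc1c(-c2ccc(OCOC)cc2OCOC)oc2cc(OC)cc(OC(C)(C)C=C)c12 | intermediate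
14 | 2-[2,4-bis(methoxymethoxy)phenyl]-6-methoxy-5-(3-methylbut-2-en-1-yl)-4-oxo-4,5-dihydrobenzofuran-3-carbaldehyde (racemic dienone, not isolated) | O=Cc1c(-c2ccc(OCOC)cc2OCOC)oc2c1C(=O)C(CC=C(C)C)C(OC)=C2 | intermediate
15 | 2-[2,4-bis(methoxymethoxy)phenyl]-4-hydroxy-6-methoxy-5-(3-methylbut-2-en-1-yl)benzofuran-3-carbaldehyde | O=Cc1c(-c2ccc(OCOC)cc2OCOC)oc2cc(OC)c(CC=C(C)C)c(O)c12 | intermediate
16 | 2-(2,4-dihydroxyphenyl)-4-hydroxy-6-methoxy-5-(3-methylbut-2-en-1-yl)benzofuran-3-carbaldehyde | COc1cc2oc(-c3ccc(O)cc3O)c(C=O)c2c(O)c1CC=C(C)C | target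

Total step count: 11 steps.
Longest linear sequence: 10 steps (steps 2 to 11, from 3 to 16); the ring A branch from 1 runs through 9 steps.

Steps most likely to fail

1. Step 5 (reductive keto–ester coupling). The ketyl may dimerize intermolecularly, the ketone may be reduced without ring closure, the aryl ester may be cleaved reductively, the coupling may stall before deoxygenation, or MOM acetals may be lost to Lewis-acidic titanium chlorides. The fallback forms the same C2=C3 bond by an intramolecular Wittig reaction; it sets out from 2 and 5 and comes back to the route at 8. NaBH4 in MeOH should reduce 2 to 1-[2-(benzyloxy)-6-hydroxy-4-methoxyphenyl]ethanol F1. PPh3·HBr in hot MeCN should convert it, through the ortho-quinone methide, into {1-[2-(benzyloxy)-6-hydroxy-4-methoxyphenyl]ethyl}triphenylphosphonium bromide F2. Acid 5 is converted under neutral conditions with 1-chloro-N,N,2-trimethylprop-1-en-1-amine into 2,4-bis(methoxymethoxy)benzoyl chloride F3. F2, F3 and Et3N in refluxing toluene should first give {1-[2-(benzyloxy)-4-methoxy-6-{[2,4-bis(methoxymethoxy)benzoyl]oxy}phenyl]ethyl}triphenylphosphonium bromide F4 in the flask. Its ylide should then attack the neighbouring ester carbonyl and expel Ph3P=O to give 8.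

2. Step 6 (oxidation of the C3 methyl group). The oxidation may stop at the alcohol, electron-rich ring A may undergo electrophilic selenation, or acetals may be lost in hot selenous acid. The fallback raises the oxidation level in two stages by a hydride-abstraction route; it sets out from 8 and comes back at 9. DDQ (1 equiv) in dioxane/AcOH should abstract hydride from the methyl group, the stabilized cation being captured as {4-(benzyloxy)-2-[2,4-bis(methoxymethoxy)phenyl]-6-methoxybenzofuran-3-yl}methyl acetate F5. K2CO3 in MeOH should then give {4-(benzyloxy)-2-[2,4-bis(methoxymethoxy)phenyl]-6-methoxybenzofuran-3-yl}methanol F6. MnO2 in CH2Cl2 should oxidize this benzylic-type alcohol to 9.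

3. Step 11 (MOM removal beside the prenyl group). Under acid the O4 hydroxyl may add to the protonated prenyl double bond (chroman formation), the alkene may be hydrated, or acetal cleavage may remain incomplete at the mild temperature needed. The fallback moves the acid step ahead of the alkene, so that the last step is a neutral thermal rearrangement; it sets out from 12 and comes back at 16.
   - Deprotection: 3 M aq. HCl in THF applied to 12 should give 2-(2,4-dihydroxyphenyl)-6-methoxy-4-[(2-methylbut-3-yn-2-yl)oxy]benzofuran-3-carbaldehyde F7, because a tertiary propargylic aryl ether ionizes far less readily than an allylic one.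
   - Semihydrogenation: H2 over Pd/CaCO3 poisoned with Pb(OAc)2 with quinoline should give 2-(2,4-dihydroxyphenyl)-6-methoxy-4-[(2-methylbut-3-en-2-yl)oxy]benzofuran-3-carbaldehyde F8.
   - Claisen shift: heating in N,N-diethylaniline at 130 °C should give 2-(2,4-dihydroxyphenyl)-6-methoxy-5-(3-methylbut-2-en-1-yl)-4-oxo-4,5-dihydrobenzofuran-3-carbaldehyde F9 in the flask, which enolizes to 16.

Further compounds
F1 | step 5 | 1-[2-(benzyloxy)-6-hydroxy-4-methoxyphenyl]ethanol (racemic) | CC(O)c1c(OCc2ccccc2)cc(OC)cc1O
F2 | step 5 | {1-[2-(benzyloxy)-6-hydroxy-4-methoxyphenyl]ethyl}triphenylphosphonium bromide (racemic) | CC(c1c(OCc2ccccc2)cc(OC)cc1O)[P+](c1ccccc1)(c1ccccc1)c1ccccc1.[Br-]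
F3 | step 5 | 2,4-bis(methoxymethoxy)benzoyl chloride | O=C(Cl)c1ccc(OCOC)cc1OCOC
F4 | step 5 | {1-[2-(benzyloxy)-4-methoxy-6-{[2,4-bis(methoxymethoxy)benzoyl]oxy}phenyl]ethyl}triphenylphosphonium bromide (racemic, not isolated) | CC(c1c(OCc2ccccc2)cc(OC)cc1OC(=O)c1ccc(OCOC)cc1OCOC)[P+](c1ccccc1)(c1ccccc1)c1ccccc1.[Br-]
F5 | step 6 | {4-(benzyloxy)-2-[2,4-bis(methoxymethoxy)phenyl]-6-methoxybenzofuran-3-yl}methyl acetate | CC(=O)OCc1c(-c2ccc(OCOC)cc2OCOC)oc2cc(OC)cc(OCc3ccccc3)c12
F6 | step 6 | {4-(benzyloxy)-2-[2,4-bis(methoxymethoxy)phenyl]-6-methoxybenzofuran-3-yl}methanol | OCc1c(-c2ccc(OCOC)cc2OCOC)oc2cc(OC)cc(OCc3ccccc3)c12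
F7 | step 11 | 2-(2,4-dihydroxyphenyl)-6-methoxy-4-[(2-methylbut-3-yn-2-yl)oxy]benzofuran-3-carbaldehyde | O=Cc1c(-c2ccc(O)cc2O)oc2cc(OC)cc(OC(C)(C)C#C)c12
F8 | step 11 | 2-(2,4-dihydroxyphenyl)-6-methoxy-4-[(2-methylbut-3-en-2-yl)oxy]benzofuran-3-carbaldehyde | O=Cc1c(-c2ccc(O)cc2O)oc2cc(OC)cc(OC(C)(C)C=C)c12
F9 | step 11 | 2-(2,4-dihydroxyphenyl)-6-methoxy-5-(3-methylbut-2-en-1-yl)-4-oxo-4,5-dihydrobenzofuran-3-carbaldehyde (racemic dienone, not isolated) | O=Cc1c(-c2ccc(O)cc2O)oc2c1C(=O)C(CC=C(C)C)C(OC)=C2
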